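## Structural features

The target is a flavonol: a benzene ring A fused to a 4-pyranone ring C (a 4H-chromen-4-one), with a 4-hydroxyphenyl ring B on C2 and a hydroxyl on C3. Ring A is pentasubstituted: O1 on C8a, the C4 carbonyl on C4a, hydroxyls on C5 and C6, a hydrogen sulfate ester on O7, and its only hydrogen on C8. There is no stereocentre, so the problem is purely regiochemical: five contiguous substituents on ring A, and one sulfate on a single oxygen out of five phenolic or enolic ones. The aryl sulfate monoester is the fragile group, because protic and Lewis acids cleave it, so it cannot be present when alkyl ethers are removed; the free 5,6-dihydroxy array is also easily oxidised in basic, aerated solution. O7 differs from the other oxygens in being para to the acyl-bearing C4a, which makes its phenol the most acidic and its esters the most labile; a late differentiation can use this. The key step exploits the ortho pair C8a–O1 / C4a–C4 lying next to the C5 oxygen. This is the array left when a carboxylate adds to a 3-alkoxyaryne at the carbon remote from the alkoxy group and the acyl group then moves from oxygen to the neighbouring carbanion. Because the other ring A oxygens are contiguous (C5, C6, C7), the aryne can come from a symmetric 3,4,5-trioxygenated phenol, for which only one ortho-functionalised precursor exists.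

## Logic of the disconnections

20 to 18 (through 19): the four acetyl–oxygen bonds on O3, O5, O6 and O4' and the counter-ion are cut. The sulfate cannot survive ether cleavage, so it must be in place only when the remaining protecting groups leave under mild nucleophilic, non-acidic conditions. The gain is that every hazard to the S–O bond is confined to one cold step; the demand is aminolysis without air, followed by a brief cation-for-proton exchange.

18 to 17: the O7–S bond is cut. With one free hydroxyl in 17 the site of sulfation is unambiguous. The forward step needs an electrophilic sulfur trioxide transfer that leaves aryl esters untouched and is faster than any acetyl shift from O6.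

17 to 16 to 15: first the O7–acetyl bond, then all five O–acetyl bonds are cut. O7 is singled out by the leaving-group ability of its phenoxide, so one chemoselective deacylation replaces the construction of a ring A with differentiated oxygens. This keeps ring A symmetric in its building block. The demand is selectivity for the 7-acetate over the 4'- and 3-acetates.

15 to 14: five O–CH3 bonds are cut. Methyl ethers are the one phenol protection that tolerates organolithium, fluoride at high temperature, the aryne and acid, and all five fall in one operation. The forward step must be exhaustive and must not open ring C, since ring-opening and reclosure on the other ortho oxygen would scramble ring A.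

14 to 13: the O1–C2 bond is cut. Ring C is a vinylogous ester, so it opens to an ortho-hydroxyaryl ketone carrying a β-methoxy enone. The forward step is an addition–elimination that needs only a leaving group on the β-carbon; alkene geometry is irrelevant.

13 to 5 and 10: the O1–C8a and C4–C4a bonds are cut together. This separates ring A, as an aryne equivalent, from one acid holding C2, C3, C4 and ring B, which is the most convergent division available. In the mapping, the triflate carbon of 5 becomes C8a and the silyl carbon becomes C4a, next to the methoxy carbon that becomes C5. The forward step must add the carboxylate at the aryne carbon remote from the flanking methoxy group, and acyl transfer must outrun protonation of the carbanion.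

5 to 2 to 1: the C–Si and O–S bonds are cut (through 4 and 3), then the C–Br bond. An ortho-silylaryl triflate comes from an ortho-bromophenol, and the symmetry of 1 allows only one monobromide. The demand is monobromination of a very electron-rich phenol without oxidation.

10 to 9 to 8: the ester O–CH3 bond and then the enol O–CH3 bond are cut. The enol ether leads back to a β-keto ester enolate. The forward steps need O- over C-methylation and an isolation of 10 that avoids strong acid.

8 to 6 and 7: the bond between the future C3 and C2 is cut, a Claisen-type acylation retron. It joins two commercial pieces, and the α-methoxy group brings the C3 oxygen in at the correct oxidation level. The demand is clean mono-acylation of an ester enolate.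

## Other disconnections considered

Alternative 1: The cut goes through ring A at C7–C8 and C5–C6. Rings B and C arrive as the pyranone ester A1 (methyl 5-(benzyloxy)-6-[4-(benzyloxy)phenyl]-2-methyl-4-oxo-4H-pyran-3-carboxylate), and C6 and C7 as methyl benzyloxyacetate A2. In the forward step the anion of the C-methyl group of A1 would be acylated by A2. The keto ester, deprotonated again at the benzyloxy-bearing carbon, would then close onto the ring ester (Dieckmann-type) and aromatise to A3 (3,6-bis(benzyloxy)-2-[4-(benzyloxy)phenyl]-5,7-dihydroxy-4H-chromen-4-one).
- In favour: the ring A pattern is fixed by connectivity and not by a directing effect, which is the equal of the chosen plan and arguably better. A3 has only O5 and O7 free, so the unchelated, more acidic O7 could be sulfated directly and the benzyl ethers removed by hydrogenolysis, which an aryl sulfate should tolerate. The endgame would be about two steps against five, without BBr3 and without a selective deacetylation; on this point the alternative is clearly better.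
- Against: A1 is a fully substituted pyranone needing its own sequence, probably as long as steps 1 to 5. The closure requires the less acidic carbanion site to react after the first acylation has created a very acidic vinylogous diketone. The 4-pyranone is open to nucleophilic ring-opening by the same bases, and A2 can self-condense.
- Comparison: structurally it is better (O7 differentiated from the start); mechanistically it is less secure than the aryne insertion, whose individual events are well understood; in step count the saving at the end is likely to be spent on A1, so the totals should be similar.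

Alternative 2: The cut is the C3–C4 bond, giving the dialdehyde A4 (2,3,4-trimethoxy-6-[1-(4-methoxyphenyl)-2-oxoethoxy]benzaldehyde). An N-heterocyclic carbene would add to the aliphatic aldehyde, and the resulting acyl anion equivalent would attack the aromatic aldehyde to give the cyclic acyloin A5 (4-hydroxy-5,6,7-trimethoxy-2-(4-methoxyphenyl)chroman-3-one). Oxidation and enolisation would then give A6 (3-hydroxy-5,6,7-trimethoxy-2-(4-methoxyphenyl)-4H-chromen-4-one).
- In favour: the step is catalytic and nearly neutral. Either regiochemical sense of the acyloin and either diastereomer converge on A6, so the alternative is the equal of the chosen plan in having no stereochemistry to control. Ring A would again come from 1 by formylation at one of two equivalent positions, so its regiochemistry is equally secure.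
- Against: A4 is an α-aryloxy aldehyde. Its carbene adduct carries an aryloxide leaving group on the adjacent carbon and is expected to expel it (the redox pathway typical of such aldehydes) before it can attack a hindered, electron-rich aromatic aldehyde. A4 is also readily enolised and would be hard to store. Its preparation needs roughly as many steps as 5 and 10 together, an oxidation must follow, and A6 still meets the same demethylation and acetate endgame.
- Comparison: no structural gain beyond a free O3, which is of no use here; mechanistically weaker; at best equal in steps, probably one longer.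

Alternative 3: The cut is the C4–C4a bond, giving the acid A7 ((E)-2-methoxy-3-(4-methoxyphenyl)-3-(3,4,5-trimethoxyphenoxy)acrylic acid). Activation of the carboxyl (P2O5 in MeSO3H, or trifluoroacetic anhydride) would acylate the aryloxy ring ortho to the ether oxygen and close ring C to A8 (3,5,6,7-tetramethoxy-2-(4-methoxyphenyl)-4H-chromen-4-one, identical with 14).
- In favour: 1 is used directly as the oxygen nucleophile, so steps 1 and 2 are not needed. The aryloxy ring is symmetric, so there is no regiochemical question at all, which is the equal of the chosen plan. A7 could come from 9 and 1 by addition–elimination and ester hydrolysis, so 14 would be reached in about two fewer steps. On step economy this alternative is the better one.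
- Against: the closure needs the carboxyl cis to the aryloxy group and strongly acidic, dehydrating conditions. A β-aryloxy-α-methoxyacrylic acid can then protonate at the α-carbon and lose the phenol or carbon dioxide, and the very electron-rich ring can be attacked intermolecularly. The addition–elimination of a phenoxide on the donor-rich, tetrasubstituted 9 is also expected to be slow.
- Comparison: structurally equal (same product, same endgame); mechanistically the risk lies in acid stability, where the chosen plan's lies in protonation of an aryl anion; shorter by about two steps.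

Key step: step 6

Assumption: the target is drawn as the free hydrogen sulfate; the sulfate is therefore carried as its pyridinium and ammonium salts, and only the last operation exchanges the cation for a proton. The acid form should be kept cold and dry, because aryl hydrogen sulfates hydrolyse under acidic conditions.

## Steps

Step 1
Reactants: 1 3,4,5-trimethoxyphenol
Product: 2 2-bromo-3,4,5-trimethoxyphenol
Conditions: NBS (1.0 equiv), CH2Cl2, –78 → 0 °C
Reagents that add atoms: N-bromosuccinimide, O=C1CCC(=O)N1Br
Why: Electrophilic aromatic bromination of a strongly activated phenol whose para position is blocked and whose two ortho positions are equivalent, so only one monobromide can form; one equivalent of reagent at low temperature limits dibromination and oxidation to a quinone.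

Step 2
Reactants: 2 2-bromo-3,4,5-trimethoxyphenol
Product: 5 3,4,5-trimethoxy-2-(trimethylsilyl)phenyl trifluoromethanesulfonate, via aryl trimethylsilyl ether 3 (not isolated), via lithium 2-silylphenolate 4 (not isolated)
Conditions: HN(SiMe3)2, THF, 70 °C, then evaporate; n-BuLi, THF, –78 °C; Tf2O, –78 °C → rt
Reagents that add atoms: hexamethyldisilazane, C[Si](C)(C)N[Si](C)(C)C; trifluoromethanesulfonic anhydride, O=S(=O)(OS(=O)(=O)C(F)(F)F)C(F)(F)F
Why: O-Silylation, then bromine–lithium exchange and an anionic 1,3 O-to-C silyl shift (retro-Brook rearrangement) driven by formation of the phenoxide, which is trapped as the triflate; this is the standard entry to ortho-silylaryl triflates from ortho-bromophenols.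

Step 3
Reactants: 6 methyl methoxyacetate; 7 4-methoxybenzoyl chloride
Product: 8 methyl 2-methoxy-3-(4-methoxyphenyl)-3-oxopropanoate (racemic)
Conditions: 6 (2.0 equiv), LiN(SiMe3)2 (2.0 equiv), THF, –78 °C; then 7 (1.0 equiv), –78 → –20 °C; cold 1 M HCl
Reagents that add atoms: none
Why: Crossed Claisen-type C-acylation of the lithium ester enolate by the acid chloride; the second equivalent of enolate deprotonates the more acidic β-keto ester as it forms and so prevents a second acylation. The new stereocentre is enolisable and becomes trigonal in step 4, so 8 is used as the racemate.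

Step 4
Reactants: 8 methyl 2-methoxy-3-(4-methoxyphenyl)-3-oxopropanoate
Product: 9 methyl (E)-2,3-dimethoxy-3-(4-methoxyphenyl)prop-2-enoate
Conditions: Cs2CO3, Me2SO4, DMF, 0 °C → rt; aq NH3 quench
Reagents that add atoms: dimethyl sulfate, COS(=O)(=O)OC
Why: O-Alkylation of a β-keto ester enolate, favoured by a hard methylating agent, a large counter-ion and a dipolar aprotic solvent, while C-methylation would have to build a quaternary carbon. The E isomer (methoxy groups trans) is drawn, but either isomer or a mixture serves, since the geometry is lost in step 7.

Step 5
Reactants: 9 methyl (E)-2,3-dimethoxy-3-(4-methoxyphenyl)prop-2-enoate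
Product: 10 (E)-2,3-dimethoxy-3-(4-methoxyphenyl)prop-2-enoic acid
Conditions: LiOH·H2O, THF–MeOH–H2O, 45 °C; cold 1 M HCl to pH 3, extract at once
Reagents that add atoms: lithium hydroxide, [Li+].[OH-]
Why: Ester saponification by acyl substitution; the tetrasubstituted, donor-rich alkene resists conjugate attack by hydroxide. The acidification is kept cold and mild because β-alkoxyacrylic acids hydrolyse and decarboxylate in strong acid.

Step 6
Reactants: 5 3,4,5-trimethoxy-2-(trimethylsilyl)phenyl trifluoromethanesulfonate; 10 (E)-2,3-dimethoxy-3-(4-methoxyphenyl)prop-2-enoic acid
Product: 13 (E)-1-(2-hydroxy-4,5,6-trimethoxyphenyl)-2,3-dimethoxy-3-(4-methoxyphenyl)prop-2-en-1-one, via 3,4,5-trimethoxybenzyne 11 (not isolated), via 2-acyloxyaryl cesium 12 (not isolated)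
Conditions: 5 (1.5 equiv), CsF (4 equiv), THF, 125 °C, sealed tube; aq NH4Cl
Reagents that add atoms: none
Why: Fluoride removes the silyl group of 5 and triflate departs to give aryne 11; the cesium carboxylate of 10 adds through oxygen to the aryne carbon remote from the flanking methoxy group, because that inductively withdrawing substituent distorts the aryne and stabilises the carbanion developing next to it, so oxygen ends on the future C8a and the charge on the future C4a in 12. The carbanion of 12 then attacks its own ester carbonyl through a four-membered transition state and the adduct collapses with O-to-C acyl transfer, as in an anionic ortho-Fries shift, forming the C4–C4a bond and the phenoxide of 13. This is the known fluoride-induced insertion of arynes into the C–O bond of carboxylic acids to give ortho-hydroxyaryl ketones, applied here to a new acid. No ring is closed and no stereocentre is formed. Two selectivities are needed: the site of carboxylate addition, secured by the methoxy group beside the aryne, and acyl transfer in preference to protonation of the carbanion or its conjugate addition to the β-carbon. The hot aprotic medium favours the intramolecular acyl shift, and the β-carbon is fully substituted and deactivated by its methoxy and anisyl donors. If part of 13 closes to 14 in the hot basic medium, this only anticipates step 7 and the mixture can be carried forward.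

Step 7
Reactants: 13 (E)-1-(2-hydroxy-4,5,6-trimethoxyphenyl)-2,3-dimethoxy-3-(4-methoxyphenyl)prop-2-en-1-one
Product: 14 3,5,6,7-tetramethoxy-2-(4-methoxyphenyl)-4H-chromen-4-one
Conditions: TsOH·H2O (20 mol %), toluene, 80 °C
Reagents that add atoms: none
Why: Acid-catalysed intramolecular addition–elimination: protonation of the enone carbonyl makes the β-carbon an oxocarbenium centre, the ortho hydroxyl closes the six-membered ring and methanol is expelled to give the aromatic pyranone. Any hydrolysis of the enol ether to the 1,3-diketone leads to the same product by cyclodehydration.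

Step 8
Reactants: 14 3,5,6,7-tetramethoxy-2-(4-methoxyphenyl)-4H-chromen-4-one
Product: 15 3,5,6,7-tetrahydroxy-2-(4-hydroxyphenyl)-4H-chromen-4-one
Conditions: BBr3 (12 equiv), CH2Cl2, –78 °C → rt; MeOH then H2O, 0 °C
Reagents that add atoms: none
Why: Lewis acid cleavage of aryl and enol methyl ethers (oxygen–boron complexation, then bromide attack on methyl); the carbonyl-chelated 5- and 3-ethers should go first, and excess reagent removes the others. Aprotic, low-temperature conditions avoid the ring-opening and reclosure (Wessely–Moser) that hot protic acid could cause.

Step 9
Reactants: 15 3,5,6,7-tetrahydroxy-2-(4-hydroxyphenyl)-4H-chromen-4-one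
Product: 16 2-(4-acetoxyphenyl)-4-oxo-4H-chromene-3,5,6,7-tetrayl tetraacetate
Conditions: Ac2O, pyridine, DMAP (cat.), rt → 50 °C
Reagents that add atoms: acetic anhydride, CC(=O)OC(C)=O
Why: Exhaustive O-acetylation with nucleophilic catalysis; the hydrogen-bonded 5-hydroxyl is the slowest and is the reason for the catalyst and mild warming. The pentaacetate also makes the air-sensitive polyphenol storable.

Step 10
Reactants: 16 2-(4-acetoxyphenyl)-4-oxo-4H-chromene-3,5,6,7-tetrayl tetraacetate
Product: 17 2-(4-acetoxyphenyl)-7-hydroxy-4-oxo-4H-chromene-3,5,6-triyl triacetate
Conditions: PhSH (1.2 equiv), imidazole (0.5 equiv), NMP, 0 °C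
Reagents that add atoms: none
Why: Chemoselective nucleophilic deacylation: the 7-acetate is the most electrophilic because its phenoxide, para to the C4a acyl carbon, is the best leaving group, which is the known basis of selective 7-O-deacetylation of flavone peracetates. With limiting thiol at 0 °C the 4'- and 3-acetates should remain, and an acetyl shift from O6 is not favoured because the acyl group is more stable on the less acidic oxygen.

Step 11
Reactants: 17 2-(4-acetoxyphenyl)-7-hydroxy-4-oxo-4H-chromene-3,5,6-triyl triacetate
Product: 18 pyridinium 3,5,6-triacetoxy-2-(4-acetoxyphenyl)-4-oxo-4H-chromen-7-yl sulfate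
Conditions: SO3·pyridine (3 equiv), pyridine, rt; evaporate, Sephadex LH-20 (MeOH)
Reagents that add atoms: sulfur trioxide–pyridine complex, [O-]S(=O)(=O)[n+]1ccccc1
Why: O-Sulfation of the only free hydroxyl, an acidic phenol partly ionised in pyridine, by sulfur trioxide transfer from its amine complex, giving the sulfate monoester as its pyridinium salt; aryl acetates are inert to this electrophile.

Step 12
Reactants: 18 pyridinium 3,5,6-triacetoxy-2-(4-acetoxyphenyl)-4-oxo-4H-chromen-7-yl sulfate
Product: 20 3,5,6-trihydroxy-2-(4-hydroxyphenyl)-4-oxo-4H-chromen-7-yl hydrogen sulfate, via ammonium sulfate salt 19 (not isolated)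
Conditions: NH3 (7 M in MeOH), 0 °C, argon; evaporate; sulfonic acid cation-exchange resin (H+ form), H2O, 0 °C; freeze-dry
Reagents that add atoms: none
Why: Ammonolysis of the four aryl and enol acetates (acyl substitution, giving acetamide) is fast at 0 °C, while the sulfate monoester anion is inert to base and nucleophiles; excluding air protects the 5,6-dihydroxy array. A brief, cold pass over the acid resin replaces ammonium by a proton to give the acid form of the target.

## Compound list

1 | 3,4,5-trimethoxyphenol | COc1cc(O)cc(OC)c1OC | starting material
2 | 2-bromo-3,4,5-trimethoxyphenol | COc1cc(O)c(Br)c(OC)c1OC | intermediate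
3 | (2-bromo-3,4,5-trimethoxyphenoxy)trimethylsilane | COc1cc(O[Si](C)(C)C)c(Br)c(OC)c1OC | intermediate
4 | lithium 3,4,5-trimethoxy-2-(trimethylsilyl)phenolate | COc1cc([O-])c([Si](C)(C)C)c(OC)c1OC.[Li+] | intermediate
5 | 3,4,5-trimethoxy-2-(trimethylsilyl)phenyl trifluoromethanesulfonate | COc1cc(OS(=O)(=O)C(F)(F)F)c([Si](C)(C)C)c(OC)c1OC | intermediate
6 | methyl methoxyacetate | COCC(=O)OC | starting material
7 | 4-methoxybenzoyl chloride | COc1ccc(cc1)C(Cl)=O | starting material
8 | methyl 2-methoxy-3-(4-methoxyphenyl)-3-oxopropanoate (racemic) | COC(C(=O)OC)C(=O)c1ccc(OC)cc1 | intermediate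
9 | methyl (E)-2,3-dimethoxy-3-(4-methoxyphenyl)prop-2-enoate | CO/C(c1ccc(OC)cc1)=C(/OC)C(=O)OC | intermediate
10 | (E)-2,3-dimethoxy-3-(4-methoxyphenyl)prop-2-enoic acid | CO/C(c1ccc(OC)cc1)=C(/OC)C(=O)O | intermediate
11 | 3,4,5-trimethoxybenzyne (1,2-didehydro-3,4,5-trimethoxybenzene) | COC1=C(OC)C(OC)=CC#C1 | intermediate
12 | cesium 2-{[(E)-2,3-dimethoxy-3-(4-methoxyphenyl)prop-2-enoyl]oxy}-4,5,6-trimethoxybenzen-1-ide | CO/C(c1ccc(OC)cc1)=C(/OC)C(=O)Oc1cc(OC)c(OC)c(OC)[c-]1.[Cs+] | intermediate
13 | (E)-1-(2-hydroxy-4,5,6-trimethoxyphenyl)-2,3-dimethoxy-3-(4-methoxyphenyl)prop-2-en-1-one | CO/C(c1ccc(OC)cc1)=C(/OC)C(=O)c1c(O)cc(OC)c(OC)c1OC | intermediate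
14 | 3,5,6,7-tetramethoxy-2-(4-methoxyphenyl)-4H-chromen-4-one | COc1ccc(cc1)-c1oc2cc(OC)c(OC)c(OC)c2c(=O)c1OC | intermediate
15 | 3,5,6,7-tetrahydroxy-2-(4-hydroxyphenyl)-4H-chromen-4-one | O=c1c(O)c(-c2ccc(O)cc2)oc2cc(O)c(O)c(O)c12 | intermediate
16 | 2-(4-acetoxyphenyl)-4-oxo-4H-chromene-3,5,6,7-tetrayl tetraacetate | CC(=O)Oc1ccc(cc1)-c1oc2cc(OC(C)=O)c(OC(C)=O)c(OC(C)=O)c2c(=O)c1OC(C)=O | intermediate
17 | 2-(4-acetoxyphenyl)-7-hydroxy-4-oxo-4H-chromene-3,5,6-triyl triacetate | CC(=O)Oc1ccc(cc1)-c1oc2cc(O)c(OC(C)=O)c(OC(C)=O)c2c(=O)c1OC(C)=O | intermediate
18 | pyridinium 3,5,6-triacetoxy-2-(4-acetoxyphenyl)-4-oxo-4H-chromen-7-yl sulfate | CC(=O)Oc1ccc(cc1)-c1oc2cc(OS(=O)(=O)[O-])c(OC(C)=O)c(OC(C)=O)c2c(=O)c1OC(C)=O.c1cc[nH+]cc1 | intermediate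
19 | ammonium 3,5,6-trihydroxy-2-(4-hydroxyphenyl)-4-oxo-4H-chromen-7-yl sulfate | O=c1c(O)c(-c2ccc(O)cc2)oc2cc(OS(=O)(=O)[O-])c(O)c(O)c12.[NH4+] | intermediate
20 | 3,5,6-trihydroxy-2-(4-hydroxyphenyl)-4-oxo-4H-chromen-7-yl hydrogen sulfate | O=c1c(O)c(-c2ccc(O)cc2)oc2cc(OS(=O)(=O)O)c(O)c(O)c12 | target

## Step count and least certain steps

Total: 12 steps. Longest linear sequence: 10 steps (steps 3 to 12, from 6 and 7); the aryne branch (steps 1 and 2) joins at step 6.

Step 6 (key step). The most likely failure is protonation of the carbanion of 12 before acyl transfer, which would divert material to the simple aryl ester. Further losses could come from arylation of the product phenoxide by a second aryne, or from slow thermal degradation of the β-alkoxyacrylate at 125 °C. Fallback: a Baker–Venkataraman construction that sets out from 1 and 7 and rejoins the route at 14. Friedel–Crafts acylation of 1 with methoxyacetic acid in BF3·OEt2 at 80 °C would give 1-(2-hydroxy-4,5,6-trimethoxyphenyl)-2-methoxyethan-1-one F1 (one product only, since both ortho positions of 1 are equivalent). O-Aroylation with 7 in pyridine would give 2-(methoxyacetyl)-3,4,5-trimethoxyphenyl 4-methoxybenzoate F2. Base (KOH in pyridine at 50 °C) would induce the O-to-C aroyl shift to 1-(2-hydroxy-4,5,6-trimethoxyphenyl)-2-methoxy-3-(4-methoxyphenyl)propane-1,3-dione F3, and cyclodehydration with catalytic H2SO4 in acetic acid would give 14.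

Step 4. Methylation on carbon instead of oxygen may compete, because the enolate is ambident and the α-carbon is only moderately hindered. Fallback: an acid-catalysed route from 8 that rejoins at 9. Trimethyl orthoformate and catalytic TsOH in methanol would convert the ketone of 8 into the dimethyl ketal methyl 2,3,3-trimethoxy-3-(4-methoxyphenyl)propanoate F4. Heating F4 with the same acid in toluene while methanol is distilled off would eliminate to 9; no enolate is involved, so C-alkylation cannot occur.

Step 10. The deacylation may not stop at one acetate (the 4'- and 3-acetates are the next most labile), or the freed 7-phenoxide may take over the acetyl group from O6, giving an isomeric phenol. Fallback: from 16, trap the phenoxide as it forms and release it later under neutral conditions, rejoining at 17. Benzyl bromide, K2CO3 and KI in refluxing acetone, the known one-flask 7-selective deacetylation–benzylation of flavone peracetates, would give 2-(4-acetoxyphenyl)-7-(benzyloxy)-4-oxo-4H-chromene-3,5,6-triyl triacetate F5. Hydrogenolysis (H2, Pd/C, ethyl acetate, rt) would then give 17 without base.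

Step 11. An acetyl shift to O7 in the basic medium before sulfation would place the sulfate on the wrong oxygen, and the salt may lose sulfur trioxide or be hard to free from excess reagent on purification. Fallback: from 17, introduce the sulfate as a neutral, chromatographable diester and rejoin at 19. 2,2,2-Trichloroethyl chlorosulfate with Et3N and DMAP in THF at 0 °C, a fast and irreversible sulfonylation, would give 2-(4-acetoxyphenyl)-4-oxo-7-{[(2,2,2-trichloroethoxy)sulfonyl]oxy}-4H-chromene-3,5,6-triyl triacetate F6. Reductive removal of the trichloroethyl group with Zn dust and ammonium formate in methanol would give ammonium 3,5,6-triacetoxy-2-(4-acetoxyphenyl)-4-oxo-4H-chromen-7-yl sulfate F7, which under the conditions of step 12 would pass through 19 to 20.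

## Further compounds

F1 | step 6 | 1-(2-hydroxy-4,5,6-trimethoxyphenyl)-2-methoxyethan-1-one | COCC(=O)c1c(O)cc(OC)c(OC)c1OC
F2 | step 6 | 2-(methoxyacetyl)-3,4,5-trimethoxyphenyl 4-methoxybenzoate | COCC(=O)c1c(OC(=O)c2ccc(OC)cc2)cc(OC)c(OC)c1OC
F3 | step 6 | 1-(2-hydroxy-4,5,6-trimethoxyphenyl)-2-methoxy-3-(4-methoxyphenyl)propane-1,3-dione (racemic) | COC(C(=O)c1ccc(OC)cc1)C(=O)c1c(O)cc(OC)c(OC)c1OC
F4 | step 4 | methyl 2,3,3-trimethoxy-3-(4-methoxyphenyl)propanoate (racemic) | COC(=O)C(OC)C(OC)(OC)c1ccc(OC)cc1
F5 | step 10 | 2-(4-acetoxyphenyl)-7-(benzyloxy)-4-oxo-4H-chromene-3,5,6-triyl triacetate | CC(=O)Oc1ccc(cc1)-c1oc2cc(OCc3ccccc3)c(OC(C)=O)c(OC(C)=O)c2c(=O)c1OC(C)=O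
F6 | step 11 | 2-(4-acetoxyphenyl)-4-oxo-7-{[(2,2,2-trichloroethoxy)sulfonyl]oxy}-4H-chromene-3,5,6-triyl triacetate | CC(=O)Oc1ccc(cc1)-c1oc2cc(OS(=O)(=O)OCC(Cl)(Cl)Cl)c(OC(C)=O)c(OC(C)=O)c2c(=O)c1OC(C)=O
F7 | step 11 | ammonium 3,5,6-triacetoxy-2-(4-acetoxyphenyl)-4-oxo-4H-chromen-7-yl sulfate | CC(=O)Oc1ccc(cc1)-c1oc2cc(OS(=O)(=O)[O-])c(OC(C)=O)c(OC(C)=O)c2c(=O)c1OC(C)=O.[NH4+]
A1 | alternative 1 | methyl 5-(benzyloxy)-6-[4-(benzyloxy)phenyl]-2-methyl-4-oxo-4H-pyran-3-carboxylate | COC(=O)c1c(C)oc(-c2ccc(OCc3ccccc3)cc2)c(OCc2ccccc2)c1=O
A2 | alternative 1 | methyl 2-(benzyloxy)acetate | COC(=O)COCc1ccccc1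
A3 | alternative 1 | 3,6-bis(benzyloxy)-2-[4-(benzyloxy)phenyl]-5,7-dihydroxy-4H-chromen-4-one | O=c1c(OCc2ccccc2)c(-c2ccc(OCc3ccccc3)cc2)oc2cc(O)c(OCc3ccccc3)c(O)c12
A4 | alternative 2 | 2,3,4-trimethoxy-6-[1-(4-methoxyphenyl)-2-oxoethoxy]benzaldehyde (racemic) | COc1ccc(cc1)C(C=O)Oc1cc(OC)c(OC)c(OC)c1C=O
A5 | alternative 2 | 4-hydroxy-5,6,7-trimethoxy-2-(4-methoxyphenyl)chroman-3-one (diastereomer mixture) | COc1ccc(cc1)C1Oc2cc(OC)c(OC)c(OC)c2C(O)C1=O
A6 | alternative 2 | 3-hydroxy-5,6,7-trimethoxy-2-(4-methoxyphenyl)-4H-chromen-4-one | COc1ccc(cc1)-c1oc2cc(OC)c(OC)c(OC)c2c(=O)c1O
A7 | alternative 3 | (E)-2-methoxy-3-(4-methoxyphenyl)-3-(3,4,5-trimethoxyphenoxy)acrylic acid | COc1ccc(cc1)/C(Oc1cc(OC)c(OC)c(OC)c1)=C(\OC)C(O)=O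
A8 | alternative 3 | 3,5,6,7-tetramethoxy-2-(4-methoxyphenyl)-4H-chromen-4-one (identical with 14) | COc1ccc(cc1)-c1oc2cc(OC)c(OC)c(OC)c2c(=O)c1OC
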